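## Retrosynthetic overview

1. The CH2 bridge is cut last: Mannich/Michael union of two 4-hydroxy-2-pyrones, hydroxytetralone fragment A (14) and naphthalenediol fragment B (18), with Eschenmoser's salt as the one-carbon unit.
2. Both fragments come from one 1,5-diketone, 10. Fragment A arises by intramolecular aldol addition of the acetyl enolate to the benzoyl ketone, which closes the tetralone ring and sets both stereocentres relative to each other; the enantiomers are then separated. Fragment B arises by aldol condensation and aromatisation of the same diketone.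
3. Diketone 10 comes from Pd-catalysed α-arylation of phenacylpyrone 8 (Claisen acylation of O-protected triacetic acid lactone with methyl benzoate) with aryl triflate 3 (from 2',6'-dihydroxyacetophenone).
4. Ring order: the benzene and pyrone rings are bought in; the hydroxytetralone ring of A and the second naphthalene ring of B are closed by the aldol steps; the final union forms no ring.

Assumption: the left half is numbered as a 3,4-dihydronaphthalen-1(2H)-one (C1 = C=O, C3 = C(OH)Ph, C4 = CH-pyranonyl); read this way the target SMILES is (3R,4R) with OH and pyranonyl trans, which is (1R,2R) in the substituent numbering used in the names below.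

## Route

Step 1
Reactants: 1 1-(2,6-dihydroxyphenyl)ethan-1-one
Product: 2 1-[2-(benzyloxy)-6-hydroxyphenyl]ethan-1-one
Conditions: BnBr (1.05 equiv), K2CO3 (1.2 equiv), acetone, reflux
Reagents that add atoms: benzyl bromide, BrCc1ccccc1
Why: Williamson etherification stops at the mono-ether because the remaining hydroxyl is locked in a hydrogen bond to the acetyl carbonyl and is far less nucleophilic.

Step 2
Reactants: 2 1-[2-(benzyloxy)-6-hydroxyphenyl]ethan-1-one
Product: 3 2-acetyl-3-(benzyloxy)phenyl trifluoromethanesulfonate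
Conditions: (CF3SO2)2O (1.2 equiv), pyridine (3 equiv), CH2Cl2, 0 °C
Reagents that add atoms: trifluoromethanesulfonic anhydride, O=S(=O)(OS(=O)(=O)C(F)(F)F)C(F)(F)F
Why: O-sulfonylation of the chelated phenol with the highly electrophilic anhydride turns the second oxygen into a cross-coupling handle ortho to the acetyl group.

Step 3
Reactants: 4 4-hydroxy-6-methyl-2H-pyran-2-one
Product: 5 4-[(4-methoxybenzyl)oxy]-6-methyl-2H-pyran-2-one
Conditions: 4-methoxybenzyl alcohol (1.1 equiv), PPh3, DIAD, THF, 0 °C to rt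
Reagents that add atoms: 4-methoxybenzyl alcohol, COc1ccc(CO)cc1
Why: Mitsunobu O-alkylation of the vinylogous acid (pKa about 5) at O4 installs an acid-labile ether that masks the pyrone oxygen during the base and palladium steps.

Step 4
Reactants: 5 4-[(4-methoxybenzyl)oxy]-6-methyl-2H-pyran-2-one; 6 methyl benzoate
Product: 8 4-[(4-methoxybenzyl)oxy]-6-(2-oxo-2-phenylethyl)-2H-pyran-2-one, via lithium dienolate 7 (not isolated)
Conditions: LiN(SiMe3)2 (2.2 equiv), THF, −78 °C; then 6 (1.1 equiv), −78 to −20 °C; 1 M HCl quench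
Reagents that add atoms: none
Why: Crossed Claisen condensation in which the 6-methyl group of the vinylogous ester is deprotonated to the extended enolate 7, which acylates the non-enolisable ester at its terminal carbon while the second equivalent of base drives the reaction by deprotonating the more acidic product.

Step 5
Reactants: 3 2-acetyl-3-(benzyloxy)phenyl trifluoromethanesulfonate; 8 4-[(4-methoxybenzyl)oxy]-6-(2-oxo-2-phenylethyl)-2H-pyran-2-one
Product: 9 6-{1-[2-acetyl-3-(benzyloxy)phenyl]-2-oxo-2-phenylethyl}-4-[(4-methoxybenzyl)oxy]-2H-pyran-2-one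
Conditions: Pd(OAc)2 (5 mol %), XPhos (10 mol %), K3PO4 (2.5 equiv), toluene, 80 °C
Reagents that add atoms: none
Why: Palladium-catalysed α-arylation of a deoxybenzoin-type ketone (Buchwald–Hartwig enolate arylation) in which the weak phosphate base ionises only the doubly activated methylene of 8 and the hindered product enolate is not arylated again, the new stereocentre being racemic and configurationally labile, which is of no consequence at this stage.

Step 6
Reactants: 9 6-{1-[2-acetyl-3-(benzyloxy)phenyl]-2-oxo-2-phenylethyl}-4-[(4-methoxybenzyl)oxy]-2H-pyran-2-one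
Product: 10 6-{1-[2-acetyl-3-(benzyloxy)phenyl]-2-oxo-2-phenylethyl}-4-hydroxy-2H-pyran-2-one
Conditions: CF3CO2H/CH2Cl2 (1:9), anisole (5 equiv), 0 °C, 20 min
Reagents that add atoms: none
Why: Acidolysis of the 4-methoxybenzyl vinylogous ester through the stabilised benzylic cation (trapped by anisole in a Friedel–Crafts alkylation) frees the pyrone OH, while the aryl benzyl ether and both ketones survive cold dilute acid.

Step 7
Reactants: 10 6-{1-[2-acetyl-3-(benzyloxy)phenyl]-2-oxo-2-phenylethyl}-4-hydroxy-2H-pyran-2-one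
Product: 12 rac-6-[(1R,2R)-5-(benzyloxy)-2-hydroxy-4-oxo-2-phenyl-1,2,3,4-tetrahydronaphthalen-1-yl]-4-hydroxy-2H-pyran-2-one (racemate; OH trans to pyranonyl), via dilithium enolate 11 (not isolated)
Conditions: LiN(SiMe3)2 (2.3 equiv), THF, −78 °C, 1 h; AcOH (3 equiv), −78 °C
Reagents that add atoms: none
Why: Intramolecular aldol addition (6-enolendo-exo-trig) in which the first equivalent of base forms the pyronate and thereby removes the acidifying effect of the pyrone on the methine C–H, so that the second equivalent deprotonates the unhindered acetyl methyl group kinetically and the lithium enolate adds to the benzoyl carbonyl through a lithium-bridged chair-like transition state (alkoxide axial, phenyl equatorial, pyranonyl pseudo-axial away from the peri C–H), which sets the new carbinol centre with OH trans to the pyranonyl group on the existing methine centre, the product being racemic because 10 is racemic.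

Step 8
Reactants: 12 rac-6-[(1R,2R)-5-(benzyloxy)-2-hydroxy-4-oxo-2-phenyl-1,2,3,4-tetrahydronaphthalen-1-yl]-4-hydroxy-2H-pyran-2-one
Product: 13 6-[(1R,2R)-5-(benzyloxy)-2-hydroxy-4-oxo-2-phenyl-1,2,3,4-tetrahydronaphthalen-1-yl]-4-hydroxy-2H-pyran-2-one
Conditions: preparative SFC, amylose tris(3,5-dimethylphenylcarbamate) stationary phase, CO2/MeOH (0.1 % HCO2H), 35 °C
Reagents that add atoms: none
Why: Resolution by chromatography on a chiral stationary phase delivers both stereocentres in the (1R,2R) series (assigned by X-ray or ECD), and the antipode is not wasted because acid dehydration aromatises it to 17.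

Step 9
Reactants: 13 6-[(1R,2R)-5-(benzyloxy)-2-hydroxy-4-oxo-2-phenyl-1,2,3,4-tetrahydronaphthalen-1-yl]-4-hydroxy-2H-pyran-2-one
Product: 14 6-[(1R,2R)-2,5-dihydroxy-4-oxo-2-phenyl-1,2,3,4-tetrahydronaphthalen-1-yl]-4-hydroxy-2H-pyran-2-one (fragment A)
Conditions: H2 (1 atm), Pd/C (10 wt % Pd), EtOAc, rt, 1 h
Reagents that add atoms: none
Why: Hydrogenolysis of the benzyl aryl ether under neutral conditions leaves the acid- and base-sensitive tertiary β-hydroxy ketone, the aryl ketone and the pyrone untouched and affects neither stereocentre.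

Step 10
Reactants: 10 6-{1-[2-acetyl-3-(benzyloxy)phenyl]-2-oxo-2-phenylethyl}-4-hydroxy-2H-pyran-2-one
Product: 17 6-[5-(benzyloxy)-4-hydroxy-2-phenylnaphthalen-1-yl]-4-hydroxy-2H-pyran-2-one, via aldol adduct 15 (not isolated), via naphthalenone 16 (not isolated)
Conditions: KOC(CH3)3 (4 equiv), (CH3)3COH/THF (1:1), 50 °C, N2; 1 M HCl to pH 3
Reagents that add atoms: none
Why: Intramolecular aldol condensation under equilibrating alkoxide conditions, in which aldol 15 loses water by E1cB elimination to enone 16 and the doubly activated C–H of 16 is then removed to give the aromatic naphtholate irreversibly, erasing both stereocentres.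

Step 11
Reactants: 17 6-[5-(benzyloxy)-4-hydroxy-2-phenylnaphthalen-1-yl]-4-hydroxy-2H-pyran-2-one
Product: 18 6-(4,5-dihydroxy-2-phenylnaphthalen-1-yl)-4-hydroxy-2H-pyran-2-one (fragment B)
Conditions: H2 (1 atm), Pd/C (10 wt % Pd), EtOAc/MeOH, rt, N2 work-up
Reagents that add atoms: none
Why: Hydrogenolysis of the benzyl aryl ether is fast and clean on this robust aromatic fragment.

Step 12
Reactants: 18 6-(4,5-dihydroxy-2-phenylnaphthalen-1-yl)-4-hydroxy-2H-pyran-2-one
Product: 19 6-(4,5-dihydroxy-2-phenylnaphthalen-1-yl)-3-[(dimethylamino)methyl]-4-hydroxy-2H-pyran-2-one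
Conditions: [CH2=N(CH3)2]I (1.05 equiv), MeCN, −20 to 0 °C; aqueous NaHCO3 to pH 7
Reagents that add atoms: N,N-dimethylmethyleneiminium iodide (Eschenmoser's salt), C[N+](C)=C.[I-]
Why: Mannich reaction in which the enol of the vinylogous acid attacks the preformed iminium ion at C3 of the pyrone much faster than the hydrogen-bonded naphthalenediol reacts, giving an isolable zwitterionic Mannich base.

Step 13
Reactants: 14 6-[(1R,2R)-2,5-dihydroxy-4-oxo-2-phenyl-1,2,3,4-tetrahydronaphthalen-1-yl]-4-hydroxy-2H-pyran-2-one; 19 6-(4,5-dihydroxy-2-phenylnaphthalen-1-yl)-3-[(dimethylamino)methyl]-4-hydroxy-2H-pyran-2-one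
Product: 21 wailupemycin I, via quinone methide 20 (not isolated)
Conditions: MeCN, 45 °C, N2, 4 h; cold dilute citric acid wash
Reagents that add atoms: none
Why: Retro-Mannich loss of dimethylamine from the zwitterion gives the 3-methylidene-pyran-2,4-dione 20, which is trapped in a Michael addition by C3 of the pyronate of 14 (the most nucleophilic carbon present) under near-neutral conditions that neither dehydrate the β-hydroxy ketone nor touch its two stereocentres.

## Compound list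

1 | 1-(2,6-dihydroxyphenyl)ethan-1-one | CC(=O)c1c(O)cccc1O | starting material
2 | 1-[2-(benzyloxy)-6-hydroxyphenyl]ethan-1-one | CC(=O)c1c(O)cccc1OCc1ccccc1 | intermediate
3 | 2-acetyl-3-(benzyloxy)phenyl trifluoromethanesulfonate | CC(=O)c1c(OCc2ccccc2)cccc1OS(=O)(=O)C(F)(F)F | intermediate
4 | 4-hydroxy-6-methyl-2H-pyran-2-one (triacetic acid lactone) | Cc1cc(O)cc(=O)o1 | starting material
5 | 4-[(4-methoxybenzyl)oxy]-6-methyl-2H-pyran-2-one | Cc1cc(OCc2ccc(OC)cc2)cc(=O)o1 | intermediate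
6 | methyl benzoate | COC(=O)c1ccccc1 | starting material
7 | {4-[(4-methoxybenzyl)oxy]-2-oxo-2H-pyran-6-yl}methyllithium, the lithium dienolate of 5 (not isolated) | [Li]Cc1cc(OCc2ccc(OC)cc2)cc(=O)o1 | intermediate
8 | 4-[(4-methoxybenzyl)oxy]-6-(2-oxo-2-phenylethyl)-2H-pyran-2-one | O=C(Cc1cc(OCc2ccc(OC)cc2)cc(=O)o1)c1ccccc1 | intermediate
9 | 6-{1-[2-acetyl-3-(benzyloxy)phenyl]-2-oxo-2-phenylethyl}-4-[(4-methoxybenzyl)oxy]-2H-pyran-2-one (racemic, labile stereocentre) | CC(=O)c1c(OCc2ccccc2)cccc1C(C(=O)c1ccccc1)c1cc(OCc2ccc(OC)cc2)cc(=O)o1 | intermediate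
10 | 6-{1-[2-acetyl-3-(benzyloxy)phenyl]-2-oxo-2-phenylethyl}-4-hydroxy-2H-pyran-2-one (racemic) | CC(=O)c1c(OCc2ccccc2)cccc1C(C(=O)c1ccccc1)c1cc(O)cc(=O)o1 | intermediate
11 | dilithium salt of 10, pyran-4-olate plus acetyl enolate (not isolated) | [Li+].[Li+].C=C([O-])c1c(OCc2ccccc2)cccc1C(C(=O)c1ccccc1)c1cc([O-])cc(=O)o1 | intermediate
12 | rac-6-[(1R,2R)-5-(benzyloxy)-2-hydroxy-4-oxo-2-phenyl-1,2,3,4-tetrahydronaphthalen-1-yl]-4-hydroxy-2H-pyran-2-one (racemate, both enantiomers written) | O=C1C[C@](O)(c2ccccc2)[C@H](c2cc(O)cc(=O)o2)c2cccc(OCc3ccccc3)c21.O=C1C[C@@](O)(c2ccccc2)[C@@H](c2cc(O)cc(=O)o2)c2cccc(OCc3ccccc3)c21 | intermediate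
13 | 6-[(1R,2R)-5-(benzyloxy)-2-hydroxy-4-oxo-2-phenyl-1,2,3,4-tetrahydronaphthalen-1-yl]-4-hydroxy-2H-pyran-2-one | O=C1C[C@](O)(c2ccccc2)[C@H](c2cc(O)cc(=O)o2)c2cccc(OCc3ccccc3)c21 | intermediate
14 | 6-[(1R,2R)-2,5-dihydroxy-4-oxo-2-phenyl-1,2,3,4-tetrahydronaphthalen-1-yl]-4-hydroxy-2H-pyran-2-one (fragment A) | O=C1C[C@](O)(c2ccccc2)[C@H](c2cc(O)cc(=O)o2)c2cccc(O)c21 | intermediate
15 | 6-[5-(benzyloxy)-2-hydroxy-4-oxo-2-phenyl-1,2,3,4-tetrahydronaphthalen-1-yl]-4-hydroxy-2H-pyran-2-one, mixture of stereoisomers present as potassium salts (not isolated) | O=C1CC(O)(c2ccccc2)C(c2cc(O)cc(=O)o2)c2cccc(OCc3ccccc3)c21 | intermediate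
16 | 6-[5-(benzyloxy)-4-oxo-2-phenyl-1,4-dihydronaphthalen-1-yl]-4-hydroxy-2H-pyran-2-one (not isolated) | O=C1C=C(c2ccccc2)C(c2cc(O)cc(=O)o2)c2cccc(OCc3ccccc3)c21 | intermediate
17 | 6-[5-(benzyloxy)-4-hydroxy-2-phenylnaphthalen-1-yl]-4-hydroxy-2H-pyran-2-one | O=c1cc(O)cc(-c2c(-c3ccccc3)cc(O)c3c(OCc4ccccc4)cccc23)o1 | intermediate
18 | 6-(4,5-dihydroxy-2-phenylnaphthalen-1-yl)-4-hydroxy-2H-pyran-2-one (fragment B) | O=c1cc(O)cc(-c2c(-c3ccccc3)cc(O)c3c(O)cccc23)o1 | intermediate
19 | 6-(4,5-dihydroxy-2-phenylnaphthalen-1-yl)-3-[(dimethylamino)methyl]-4-hydroxy-2H-pyran-2-one | CN(C)Cc1c(O)cc(-c2c(-c3ccccc3)cc(O)c3c(O)cccc23)oc1=O | intermediate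
20 | 6-(4,5-dihydroxy-2-phenylnaphthalen-1-yl)-3-methylidene-2H-pyran-2,4(3H)-dione (not isolated) | C=C1C(=O)C=C(-c2c(-c3ccccc3)cc(O)c3c(O)cccc23)OC1=O | intermediate
21 | wailupemycin I, 6-[(1R,2R)-2,5-dihydroxy-4-oxo-2-phenyl-1,2,3,4-tetrahydronaphthalen-1-yl]-3-{[6-(4,5-dihydroxy-2-phenylnaphthalen-1-yl)-4-hydroxy-2-oxo-2H-pyran-3-yl]methyl}-4-hydroxy-2H-pyran-2-one | O=C1C[C@](O)(c2ccccc2)[C@H](c2cc(O)c(Cc3c(O)cc(-c4c(-c5ccccc5)cc(O)c5c(O)cccc45)oc3=O)c(=O)o2)c2cccc(O)c21 | target

## Step count and risks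

Total step count: 13.
Longest linear sequence: 8 steps (1, 2, 5, 6, 7, 8, 9, 13 from compound 1; the paths from 4 through steps 3 and 4, and through 10, 11, 12 on the fragment B side, are equally long), i.e. 8/13 of the total.

Steps most likely to fail:

Step 5 (α-arylation). The stabilised, hindered enolate may undergo slow reductive elimination, the 4-methoxybenzyl group may transfer, or 9 may cyclise under warm basic conditions. The fallback makes the aryl–CH bond first and adds the benzoyl group afterwards. It sets out from 5 and 3: lithium dienolate 7 is transmetallated with ZnCl2 to {4-[(4-methoxybenzyl)oxy]-2-oxo-2H-pyran-6-yl}methylzinc chloride F1, and Negishi coupling with 3 (Pd(OAc)2/SPhos, THF, 50 °C) gives 6-[2-acetyl-3-(benzyloxy)benzyl]-4-[(4-methoxybenzyl)oxy]-2H-pyran-2-one F2. Its doubly activated CH2 is deprotonated selectively (LiN(SiMe3)2, 1.05 equiv, −78 °C) and added to benzaldehyde to give 6-{1-[2-acetyl-3-(benzyloxy)phenyl]-2-hydroxy-2-phenylethyl}-4-[(4-methoxybenzyl)oxy]-2H-pyran-2-one F3, and buffered Dess–Martin oxidation comes back to the route at 9.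

Step 7 (dianion aldol). The amide base may remove the methine proton instead of an acetyl proton, or the diastereoselectivity may be low. The fallback generates the enolate regiospecifically and without base by a samarium Reformatsky-type aldol. It sets out from 3 (with 8): TBSOTf/Et3N gives the silyl enol ether 3-(benzyloxy)-2-{1-[(tert-butyldimethylsilyl)oxy]ethenyl}phenyl trifluoromethanesulfonate F4, and arylation with 8 as in step 5 gives 6-{1-[3-(benzyloxy)-2-{1-[(tert-butyldimethylsilyl)oxy]ethenyl}phenyl]-2-oxo-2-phenylethyl}-4-[(4-methoxybenzyl)oxy]-2H-pyran-2-one F5. NBS (THF, −78 °C) converts the enol ether into 6-{1-[3-(benzyloxy)-2-(bromoacetyl)phenyl]-2-oxo-2-phenylethyl}-4-[(4-methoxybenzyl)oxy]-2H-pyran-2-one F6. SmI2 (2.2 equiv, THF, −78 °C) reduces the C–Br bond and the metal-bridged enolate closes the ring to rac-6-[(1R,2R)-5-(benzyloxy)-2-hydroxy-4-oxo-2-phenyl-1,2,3,4-tetrahydronaphthalen-1-yl]-4-[(4-methoxybenzyl)oxy]-2H-pyran-2-one F7. Brief cold CF3CO2H/anisole then removes the 4-methoxybenzyl group and the route is rejoined at 12.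

Step 13 (union of the unprotected fragments, together with the selectivity of step 12). The iminium ion or quinone methide may attack the free naphthalenediol, or symmetrical dimers may form. The fallback performs the union on the benzyl-protected partners and deprotects last. It sets out from 17 and 13: Eschenmoser's salt converts 17 into 6-[5-(benzyloxy)-4-hydroxy-2-phenylnaphthalen-1-yl]-3-[(dimethylamino)methyl]-4-hydroxy-2H-pyran-2-one F8. Warming F8 with 13 (MeCN, 45 °C) gives 6-[(1R,2R)-5-(benzyloxy)-2-hydroxy-4-oxo-2-phenyl-1,2,3,4-tetrahydronaphthalen-1-yl]-3-({6-[5-(benzyloxy)-4-hydroxy-2-phenylnaphthalen-1-yl]-4-hydroxy-2-oxo-2H-pyran-3-yl}methyl)-4-hydroxy-2H-pyran-2-one F9, and hydrogenolysis of both benzyl ethers (H2, Pd/C, EtOAc) arrives at 21.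

## Further compounds

F1 | step 5 | {4-[(4-methoxybenzyl)oxy]-2-oxo-2H-pyran-6-yl}methylzinc chloride | Cl[Zn]Cc1cc(OCc2ccc(OC)cc2)cc(=O)o1
F2 | step 5 | 6-[2-acetyl-3-(benzyloxy)benzyl]-4-[(4-methoxybenzyl)oxy]-2H-pyran-2-one | CC(=O)c1c(OCc2ccccc2)cccc1Cc1cc(OCc2ccc(OC)cc2)cc(=O)o1
F3 | step 5 | 6-{1-[2-acetyl-3-(benzyloxy)phenyl]-2-hydroxy-2-phenylethyl}-4-[(4-methoxybenzyl)oxy]-2H-pyran-2-one (mixture of stereoisomers) | CC(=O)c1c(OCc2ccccc2)cccc1C(C(O)c1ccccc1)c1cc(OCc2ccc(OC)cc2)cc(=O)o1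
F4 | step 7 | 3-(benzyloxy)-2-{1-[(tert-butyldimethylsilyl)oxy]ethenyl}phenyl trifluoromethanesulfonate | C=C(O[Si](C)(C)C(C)(C)C)c1c(OCc2ccccc2)cccc1OS(=O)(=O)C(F)(F)F
F5 | step 7 | 6-{1-[3-(benzyloxy)-2-{1-[(tert-butyldimethylsilyl)oxy]ethenyl}phenyl]-2-oxo-2-phenylethyl}-4-[(4-methoxybenzyl)oxy]-2H-pyran-2-one (racemic) | C=C(O[Si](C)(C)C(C)(C)C)c1c(OCc2ccccc2)cccc1C(C(=O)c1ccccc1)c1cc(OCc2ccc(OC)cc2)cc(=O)o1
F6 | step 7 | 6-{1-[3-(benzyloxy)-2-(bromoacetyl)phenyl]-2-oxo-2-phenylethyl}-4-[(4-methoxybenzyl)oxy]-2H-pyran-2-one (racemic) | O=C(CBr)c1c(OCc2ccccc2)cccc1C(C(=O)c1ccccc1)c1cc(OCc2ccc(OC)cc2)cc(=O)o1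
F7 | step 7 | rac-6-[(1R,2R)-5-(benzyloxy)-2-hydroxy-4-oxo-2-phenyl-1,2,3,4-tetrahydronaphthalen-1-yl]-4-[(4-methoxybenzyl)oxy]-2H-pyran-2-one (racemate, both enantiomers written) | O=C1C[C@](O)(c2ccccc2)[C@H](c2cc(OCc3ccc(OC)cc3)cc(=O)o2)c2cccc(OCc3ccccc3)c21.O=C1C[C@@](O)(c2ccccc2)[C@@H](c2cc(OCc3ccc(OC)cc3)cc(=O)o2)c2cccc(OCc3ccccc3)c21
F8 | step 13 | 6-[5-(benzyloxy)-4-hydroxy-2-phenylnaphthalen-1-yl]-3-[(dimethylamino)methyl]-4-hydroxy-2H-pyran-2-one | CN(C)Cc1c(O)cc(-c2c(-c3ccccc3)cc(O)c3c(OCc4ccccc4)cccc23)oc1=O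
F9 | step 13 | 6-[(1R,2R)-5-(benzyloxy)-2-hydroxy-4-oxo-2-phenyl-1,2,3,4-tetrahydronaphthalen-1-yl]-3-({6-[5-(benzyloxy)-4-hydroxy-2-phenylnaphthalen-1-yl]-4-hydroxy-2-oxo-2H-pyran-3-yl}methyl)-4-hydroxy-2H-pyran-2-one | O=C1C[C@](O)(c2ccccc2)[C@H](c2cc(O)c(Cc3c(O)cc(-c4c(-c5ccccc5)cc(O)c5c(OCc6ccccc6)cccc45)oc3=O)c(=O)o2)c2cccc(OCc3ccccc3)c21
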